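## Structural features

The target (C40H56O) is a carotenoid: a chain of eleven double bonds (ten conjugated and E, C7 to C6') with an open ψ end on one side and a cyclopentane (C2–C6) on the other. In carotenoid numbering C1 is the isopropenyl carbon, C2–C6 form the ring and C7 starts the polyene. The ring carries three contiguous stereocentres: C2 (S, isopropenyl), C6 (R, polyene) and the tertiary methyl carbinol C5 (S). C7 is trans to the isopropenyl group, trans to the C5 methyl and cis to the hydroxyl. C5 stands β to C7, so a free C7 carbonyl beside a free C5–OH is open to retro-aldol cleavage and β-elimination. The polyene is sensitive to light, oxygen, acid and electrophiles and is best built last by C15 + C10 + C15 carbonyl olefinations, which need C7 as a ring aldehyde. The real difficulty is the ring: a fully substituted carbinol next to a CH that must be trans to a second CH. The key step uses the fact that C6 is α to the aldehyde-level C7 while C2 is the γ-carbon of a 2-methylallyl unit, with C3–C4–C5 between them: an oxidised enol ether C6=C7 is electrophilic at C6, an allylsilane is nucleophilic at C2, and the C2–C6 bond closes the ring. C5 keeps the same spatial arrangement and descriptor (S; O > C6 > C4 > CH3) from the open chain to the target, so the key-step pair needs no structural correction.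

## Logic of the disconnections

**28 ⇒ 20 + 26.** The C11=C12 bond is cut (Wittig). This splits the molecule into a C15 ring piece and a C25 polyene aldehyde, and the hydroxyl is already free, so no deprotection is run on the C40 polyene. The forward step must form the ylide with a mild base beside a free tertiary hydroxyl and must allow Z to E equilibration of the new bond.

**26 ⇒ 23 + 24, then 23 ⇒ 22 ⇒ 21.** The C11'=C12' bond, the C11'–P bond and the vinyl–carbinol bond are cut. This traces the open end to two commercial compounds. The forward steps need mono-olefination of a symmetrical dialdehyde (used in excess) and an allylic transposition on salt formation.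

**20 ⇒ 18 ⇒ 17 ⇒ 14 + 15.** The C11–P bond and then C7=C8 are cut (Horner–Wadsworth–Emmons). A five-carbon phosphonate brings C8–C11 and the C9 methyl with E control. The silyl ether is chosen so that the acid of the salt-forming step removes it. The olefination must be faster than enolisation or β-elimination of the β-silyloxy aldehyde.

**14 ⇒ 13.** C7 is returned to its dimethyl acetal, which masks the aldehyde until use. The hydrolysis must spare a tertiary silyl ether.

**13 ⇒ 12 (key).** The C2–C6 ring bond is cut. One ring and two stereocentres disappear, leaving an open chain whose only stereocentre is C5. The forward step needs selective oxidation of the enol ether, 5-exo closure, loss of silicon towards the isopropenyl group, and facial control by C5.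

**12 ⇒ 11 ⇒ 10 ⇒ 9.** The allylic C–Si bond is cut, then the acetate and the ester level are adjusted. The allylsilane is made last, under neutral conditions, when the enol ether already exists. The reverse order would require an enol ether to be made from a C7 acetal by Lewis acid in a chain that already holds a nucleophilic alkene six atoms away, which invites Prins or Hosomi–Sakurai closure to a cyclohexane. The silylation must be regioselective, E-selective and inert to the enol ether.

**9 ⇒ 8 ⇒ 7.** C6=C7 (methoxymethylene Wittig) and C2=C1 (stabilised Wittig) are cut. Both alkenes come from one dialdehyde under basic, cation-free conditions. The stabilised ylide must choose the unhindered formyl group (C2) over the neopentyl-type one (C6), so it is used first.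

**7 ⇒ 5 ⇒ 4 ⇒ 3 ⇒ 2 ⇒ 1.** Both carbonyls are traced to the two alkenes of 5. The tertiary allylic carbinol 4 comes from epoxy alcohol 2 by reductive transposition through 3, and 2 from 1 by asymmetric epoxidation. C5 is thus set by reagent control on a cheap allylic alcohol. The C–O bond at the quaternary carbon must not be touched on the way.

## Other disconnections considered

**Alternative 1:** The cut is C5–C6, with a temporary O–C7 bond. Cleaving the ring alkene of (S)-limonene A1 and oxidising would give the keto acid A2, (3S)-6-oxo-3-(prop-1-en-2-yl)heptanoic acid. Carboxyl activation with a nucleophilic amine catalyst would form an ammonium enolate that adds to the methyl ketone, and the alkoxide would close the cis-fused β-lactone A3.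
- In favour: C2 comes from the chiral pool; the four-membered ring can only be cis-fused, so the C5 oxygen and C7 are forced onto one face; C7 stays at the acid level, which excludes retro-aldol loss.
- Against: only the C2 substituent steers the aldol step and must end anti to the lactone; the ring alkene of A1 must be cleaved beside the isopropenyl group; A3 still needs opening, protection and adjustment of C7, and a β-lactone can lose CO2.
- Comparison: on the C5/C6 relation the alternative is the better, because a geometric constraint replaces a conformational preference. On the C2/C6 relation and on absolute configuration the two are equal. On step economy the alternative is the better: A3 would take about three steps and the stage of 14 perhaps seven, against twelve. The chosen plan delivers C7 directly as a protected aldehyde with the carbinol already silylated.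

**Alternative 2:** No ring bond is made; the cuts are C1–C2 and C6–C7 on cyclopent-2-en-1-one A4. An isopropenyl Grignard reagent would add 1,4 under a copper–chiral ferrocenyl diphosphine catalyst, the enolate would be silylated and then alkylated by an orthoformate with a boron Lewis acid to give A5. Methyl addition anti to the acetal arm and silylation would reach the skeleton of 13.
- In favour: three to four steps to the stage of 13; the chiral element is catalytic; the C2/C6 trans relation follows from enolate alkylation anti to the β-substituent; C7 arrives as the same acetal.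
- Against: everything depends on the enantioselectivity of an sp2 Grignard addition to a five-membered enone, an unfavourable pairing in which 1,2-addition and low selectivity are likely; the methyl addition must outrun enolisation, and its facial course fixes C5.
- Comparison: on step economy and on the C2/C6 relation the alternative is clearly the better, and it needs no special equipment. On absolute configuration the chosen plan is the better (reagent-controlled epoxidation). On the C5 configuration the two are equal, each relying on one substrate-controlled event.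

**Alternative 3:** The cut is C2–C3, made by migration. A Diels–Alder adduct would be elaborated to the cis-diol monomesylate A6, whose ring holds C1, C2, C6, C5, C4 and C3. A potassium alkoxide base would form the tertiary C1 alkoxide, and the ring bond C1–C3, anti-periplanar to the mesylate, would shift to C2 with inversion to give the acetylcyclopentane A7. Methylenation, debenzylation and oxidation would follow.
- In favour: the shift is stereospecific, so C2 needs no facial choice; a cis-diol monomesylate cannot close to an epoxide; C7 stays at the alcohol level until late.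
- Against: A6 carries four stereocentres that must all be set first (enantioselective cycloaddition, face-selective dihydroxylation, selective sulfonylation), and three operations follow the contraction; methyl or hydride shifts must be excluded by conformation.
- Comparison: on the reliability of the ring-forming event the alternative is the better (stereospecific against stereoselective). On the C5/C6 relation it is equal or better. On step economy and protecting-group traffic it is clearly the worse, probably by five or more steps.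

Key step: step 11

**Assumptions (remarks on the chemistry)**
- The C5 oxygen is carried as a triethylsilyl ether instead of a bulkier silyl ether, so that it falls off under the acid of step 15 and no deprotection is needed on the C40 polyene.
- Step 7 should give both geometric isomers at C6=C7; compounds 9–12 are written as the E isomer, and Z material can be carried along because C7 becomes an sp3 acetal carbon in step 11.
- Compound 21 is used as its (3E,5E) isomer; the salt 23 is purified by crystallisation.

## Route

**Step 1**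
Reactants: 1 geraniol
Product: 2 [(2S,3S)-3-methyl-3-(4-methylpent-3-en-1-yl)oxiran-2-yl]methanol
Conditions: Ti(OiPr)4 (cat.), L-(+)-diethyl tartrate (cat.), t-BuOOH, 4 Å molecular sieves, CH2Cl2, −20 °C
Reagents that add atoms: tert-butyl hydroperoxide, CC(C)(C)OO
Why: Katsuki–Sharpless asymmetric epoxidation; the L-(+)-tartrate titanium complex delivers oxygen to the face that gives the (2S,3S) epoxide and so sets the later C5; the remote alkene has no directing hydroxyl and stays.

**Step 2**
Reactants: 2 [(2S,3S)-3-methyl-3-(4-methylpent-3-en-1-yl)oxiran-2-yl]methanol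
Product: 3 (2R,3S)-2-(iodomethyl)-3-methyl-3-(4-methylpent-3-en-1-yl)oxirane
Conditions: I2, PPh3, imidazole, Et2O/MeCN, 0 °C
Reagents that add atoms: iodine, II
Why: Appel-type iodination of the primary alcohol under imidazole buffering, which leaves the epoxide and both stereocentres untouched (the descriptor at C2 changes only by priority).

**Step 3**
Reactants: 3 (2R,3S)-2-(iodomethyl)-3-methyl-3-(4-methylpent-3-en-1-yl)oxirane
Product: 4 (3S)-3,7-dimethylocta-1,6-dien-3-ol
Conditions: Zn dust, EtOH, 70 °C
Reagents that add atoms: none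
Why: Zinc inserts into the C–I bond and the organozinc opens the epoxide by β-elimination (Boord-type reductive elimination); the C–O bond at the quaternary carbon is retained, so the carbinol keeps its configuration.

**Step 4**
Reactants: 4 (3S)-3,7-dimethylocta-1,6-dien-3-ol
Product: 5 triethyl{[(3S)-3,7-dimethylocta-1,6-dien-3-yl]oxy}silane
Conditions: Et3SiOTf, 2,6-lutidine, CH2Cl2, −78 → 0 °C
Reagents that add atoms: triethylsilyl trifluoromethanesulfonate, CC[Si](CC)(CC)OS(=O)(=O)C(F)(F)F
Why: Silyl triflate with a hindered pyridine base silylates tertiary allylic alcohols without ionising them.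

**Step 5**
Reactants: 5 triethyl{[(3S)-3,7-dimethylocta-1,6-dien-3-yl]oxy}silane
Product: 7 (2S)-2-methyl-2-[(triethylsilyl)oxy]pentanedial, via bis-ozonide 6 (not isolated)
Conditions: O3, CH2Cl2, −78 °C; then PPh3, −78 °C → rt
Reagents that add atoms: ozone, [O-][O+]=O
Why: Ozonolysis (Criegee mechanism) of both alkenes with reductive work-up; the formyl group on the quaternary carbon cannot enolise, so C5 is safe, and the crude dialdehyde is used at once.

**Step 6**
Reactants: 7 (2S)-2-methyl-2-[(triethylsilyl)oxy]pentanedial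
Product: 8 ethyl (2E,6S)-2,6-dimethyl-7-oxo-6-[(triethylsilyl)oxy]hept-2-enoate
Conditions: Ph3P=C(CH3)CO2Et (1.0 equiv, slow addition), CH2Cl2, 0 °C → rt
Reagents that add atoms: ethyl 2-(triphenyl-λ5-phosphanylidene)propanoate, CCOC(=O)C(C)=P(c1ccccc1)(c1ccccc1)c1ccccc1
Why: Wittig reaction of a stabilised, α-branched ylide, which is E-selective and should choose the unhindered CH2–CHO over the formyl group on the fully substituted carbon; this installs C1 with its methyl and the future silylmethyl carbon.

**Step 7**
Reactants: 8 ethyl (2E,6S)-2,6-dimethyl-7-oxo-6-[(triethylsilyl)oxy]hept-2-enoate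
Product: 9 ethyl (2E,6S,7E)-8-methoxy-2,6-dimethyl-6-[(triethylsilyl)oxy]octa-2,7-dienoate
Conditions: MeOCH2PPh3Cl, KN(SiMe3)2, THF, −78 °C; then 8, −78 → 0 °C
Reagents that add atoms: (methoxymethyl)triphenylphosphonium chloride, COC[P+](c1ccccc1)(c1ccccc1)c1ccccc1.[Cl-]
Why: Wittig methoxymethylenation brings in C7 as the enol ether under basic, cation-free conditions; the non-enolisable aldehyde reacts faster than the conjugated ester at low temperature.

**Step 8**
Reactants: 9 ethyl (2E,6S,7E)-8-methoxy-2,6-dimethyl-6-[(triethylsilyl)oxy]octa-2,7-dienoate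
Product: 10 (2E,6S,7E)-8-methoxy-2,6-dimethyl-6-[(triethylsilyl)oxy]octa-2,7-dien-1-ol
Conditions: i-Bu2AlH, CH2Cl2, −78 °C
Reagents that add atoms: none
Why: 1,2-Reduction of the enoate to the E allylic alcohol; enol ether and silyl ether are inert to the hydride, and work-up is kept basic.

**Step 9**
Reactants: 10 (2E,6S,7E)-8-methoxy-2,6-dimethyl-6-[(triethylsilyl)oxy]octa-2,7-dien-1-ol
Product: 11 (2E,6S,7E)-8-methoxy-2,6-dimethyl-6-[(triethylsilyl)oxy]octa-2,7-dien-1-yl acetate
Conditions: Ac2O, pyridine, DMAP (cat.), CH2Cl2, 0 °C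
Reagents that add atoms: acetic anhydride, CC(=O)OC(C)=O
Why: Base-buffered acylation of the primary allylic alcohol, which the enol ether tolerates.

**Step 10**
Reactants: 11 (2E,6S,7E)-8-methoxy-2,6-dimethyl-6-[(triethylsilyl)oxy]octa-2,7-dien-1-yl acetate
Product: 12 triethyl{[(1E,3S,6E)-1-methoxy-3,7-dimethyl-8-(trimethylsilyl)octa-1,6-dien-3-yl]oxy}silane
Conditions: Me3SiSiMe3, Pd(dba)2 (cat.), LiCl, DMF, 100 °C
Reagents that add atoms: hexamethyldisilane, C[Si](C)(C)[Si](C)(C)C
Why: Palladium-catalysed silylation of an allylic acetate with a disilane: zerovalent palladium gives the π-allyl complex, the Si–Si bond transmetalates, and reductive elimination at the unhindered CH2 terminus of the syn complex gives the linear E allylsilane under neutral conditions.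

**Step 11**
Reactants: 12 triethyl{[(1E,3S,6E)-1-methoxy-3,7-dimethyl-8-(trimethylsilyl)octa-1,6-dien-3-yl]oxy}silane
Product: 13 triethyl{[(1S,2R,3S)-2-(dimethoxymethyl)-1-methyl-3-(prop-1-en-2-yl)cyclopentyl]oxy}silane
Conditions: reticulated vitreous carbon anode, Pt cathode, undivided cell, constant current (about 2.2 F/mol), 0.1 M LiClO4, 2,6-lutidine, MeOH/THF, rt
Reagents that add atoms: methanol, CO
Why: This is an anodic olefin coupling of an enol ether radical cation with an allylsilane, a known reaction type. The enol ether is the most easily oxidised π system and loses one electron at the anode; its C6 terminus becomes electrophilic and is attacked by the γ-carbon C2 of the allylsilane, closing the cyclopentane 5-exo-trig with respect to both alkenes, helped by the fully substituted C5 (Thorpe–Ingold effect). The β-silyl cation at C1 gives up Me3Si to methanol, so only the isopropenyl alkene can form, and the α-methoxy radical at C7 loses the second electron and is trapped by methanol as the dimethyl acetal. C5 is untouched, and C2 and C6 are set under substrate control. The trans relation C2/C6 should follow from an extended transition state in which the exocyclic termini C1 and C7 both lie pseudo-equatorial on the forming ring. With respect to C5, the tether carbon C4 must stand perpendicular to the C6=C7 plane, which leaves the positions beside C7 and beside C6–H to the other two substituents; the small, electron-rich silyloxy oxygen beside the electron-poor C7 and the methyl outside should give C7 cis to oxygen and the methyl cis to the isopropenyl group. The step needs chemoselective oxidation (the product alkene and the silyl ethers are harder to oxidise, and initial oxidation of the allylsilane would lead to the same bond) and an acid-free medium, which 2,6-lutidine secures for enol ether, acetal and silyl ether. A C6 epimer would still be correctable by base at the stage of 14, where the wanted isomer is the more stable one.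

**Step 12**
Reactants: 13 triethyl{[(1S,2R,3S)-2-(dimethoxymethyl)-1-methyl-3-(prop-1-en-2-yl)cyclopentyl]oxy}silane
Product: 14 (1R,2S,5S)-2-methyl-5-(prop-1-en-2-yl)-2-[(triethylsilyl)oxy]cyclopentane-1-carbaldehyde
Conditions: PPTS (cat.), acetone/H2O, 40 °C
Reagents that add atoms: water, O
Why: Mild acid-catalysed acetal hydrolysis in wet acetone; a tertiary triethylsilyl ether should survive a pyridinium acid, and the silyl group keeps the β-oxygenated aldehyde from retro-aldol cleavage.

**Step 13**
Reactants: 14 (1R,2S,5S)-2-methyl-5-(prop-1-en-2-yl)-2-[(triethylsilyl)oxy]cyclopentane-1-carbaldehyde; 15 ethyl (2E)-4-(diethoxyphosphoryl)-3-methylbut-2-enoate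
Product: 17 ethyl (2E,4E)-3-methyl-5-{(1R,2S,5S)-2-methyl-5-(prop-1-en-2-yl)-2-[(triethylsilyl)oxy]cyclopentyl}penta-2,4-dienoate, via lithiated phosphonate 16 (not isolated)
Conditions: LiN(SiMe3)2, THF, −78 °C; then 14, −78 → 0 °C
Reagents that add atoms: none
Why: Horner–Wadsworth–Emmons olefination with a vinylogous phosphonate forms C7=C8 with E selectivity and adds C8–C11; addition of the stabilised anion to the aldehyde at low temperature should outrun enolisation at C6.

**Step 14**
Reactants: 17 ethyl (2E,4E)-3-methyl-5-{(1R,2S,5S)-2-methyl-5-(prop-1-en-2-yl)-2-[(triethylsilyl)oxy]cyclopentyl}penta-2,4-dienoate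
Product: 18 (2E,4E)-3-methyl-5-{(1R,2S,5S)-2-methyl-5-(prop-1-en-2-yl)-2-[(triethylsilyl)oxy]cyclopentyl}penta-2,4-dien-1-ol
Conditions: i-Bu2AlH, CH2Cl2, −78 °C
Reagents that add atoms: none
Why: 1,2-Reduction of the dienoate to the dienol; no stereocentre is involved.

**Step 15**
Reactants: 18 (2E,4E)-3-methyl-5-{(1R,2S,5S)-2-methyl-5-(prop-1-en-2-yl)-2-[(triethylsilyl)oxy]cyclopentyl}penta-2,4-dien-1-ol
Product: 20 {(2E,4E)-5-[(1R,2S,5S)-2-hydroxy-2-methyl-5-(prop-1-en-2-yl)cyclopentyl]-3-methylpenta-2,4-dien-1-yl}triphenylphosphonium bromide, via silylated phosphonium bromide 19 (not isolated)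
Conditions: PPh3·HBr, MeOH, 0 °C → rt
Reagents that add atoms: triphenylphosphine hydrobromide, Br.c1ccc(cc1)P(c1ccccc1)c1ccccc1
Why: Acid-mediated allylic substitution of the dienol by PPh3 at the primary terminus, the standard route to C15 carotenoid salts; the same acidic methanol cleaves the tertiary silyl ether at the Si–O bond, so C5 keeps its configuration.

**Step 16**
Reactants: 21 pseudoionone
Product: 22 (4E,6E)-3,7,11-trimethyldodeca-1,4,6,10-tetraen-3-ol (racemic)
Conditions: CH2=CHMgBr, THF, 0 °C
Reagents that add atoms: vinylmagnesium bromide, C=C[Mg]Br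
Why: Grignard 1,2-addition to the dienone; the new carbinol centre is lost in the next step.

**Step 17**
Reactants: 22 (4E,6E)-3,7,11-trimethyldodeca-1,4,6,10-tetraen-3-ol
Product: 23 [(2E,4E,6E)-3,7,11-trimethyldodeca-2,4,6,10-tetraen-1-yl]triphenylphosphonium bromide
Conditions: PPh3·HBr, MeOH, rt
Reagents that add atoms: triphenylphosphine hydrobromide, Br.c1ccc(cc1)P(c1ccccc1)c1ccccc1
Why: Ionisation of the tertiary allylic alcohol and capture by PPh3 at the primary terminus (allylic transposition) gives the conjugated salt, and the E isomer crystallises.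

**Step 18**
Reactants: 23 [(2E,4E,6E)-3,7,11-trimethyldodeca-2,4,6,10-tetraen-1-yl]triphenylphosphonium bromide; 24 (2E,4E,6E)-2,7-dimethylocta-2,4,6-trienedial
Product: 26 (2E,4E,6E,8E,10E,12E,14E)-2,7,11,15,19-pentamethylicosa-2,4,6,8,10,12,14,18-octaenal, via ylide 25 (not isolated)
Conditions: NaOMe, CH2Cl2/MeOH, 0 °C → rt (24 in excess); then heptane, 80 °C
Reagents that add atoms: none
Why: Wittig mono-olefination of the symmetrical dialdehyde, used in excess to suppress double coupling, forms C11'=C12'; heating equilibrates the new disubstituted bond to E.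

**Step 19**
Reactants: 20 {(2E,4E)-5-[(1R,2S,5S)-2-hydroxy-2-methyl-5-(prop-1-en-2-yl)cyclopentyl]-3-methylpenta-2,4-dien-1-yl}triphenylphosphonium bromide; 26 (2E,4E,6E,8E,10E,12E,14E)-2,7,11,15,19-pentamethylicosa-2,4,6,8,10,12,14,18-octaenal
Product: 28 (1S,2R,3S)-2-[(1E,3E,5E,7E,9E,11E,13E,15E,17E,19E)-3,7,12,16,20,24-hexamethylpentacosa-1,3,5,7,9,11,13,15,17,19,23-undecaen-1-yl]-1-methyl-3-(prop-1-en-2-yl)cyclopentan-1-ol, via ylide 27 (not isolated)
Conditions: NaOMe, CH2Cl2/MeOH, 0 °C → rt, dark, argon; then heptane, 80 °C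
Reagents that add atoms: none
Why: Wittig olefination forms C11=C12 and completes the C40 chain; the semi-stabilised ylide tolerates the free tertiary hydroxyl, and mild heating should convert the Z isomer of the new bond to the all-E target without touching the ring stereocentres.

## Compound list

1 | geraniol, (2E)-3,7-dimethylocta-2,6-dien-1-ol | CC(C)=CCC/C(C)=C/CO | starting material
2 | [(2S,3S)-3-methyl-3-(4-methylpent-3-en-1-yl)oxiran-2-yl]methanol | OC[C@@H]1O[C@@]1(C)CCC=C(C)C | intermediate
3 | (2R,3S)-2-(iodomethyl)-3-methyl-3-(4-methylpent-3-en-1-yl)oxirane | IC[C@@H]1O[C@@]1(C)CCC=C(C)C | intermediate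
4 | (3S)-3,7-dimethylocta-1,6-dien-3-ol | C=C[C@@](C)(O)CCC=C(C)C | intermediate
5 | triethyl{[(3S)-3,7-dimethylocta-1,6-dien-3-yl]oxy}silane | C=C[C@@](C)(O[Si](CC)(CC)CC)CCC=C(C)C | intermediate
6 | triethyl{[(2S)-4-(5,5-dimethyl-1,2,4-trioxolan-3-yl)-2-(1,2,4-trioxolan-3-yl)butan-2-yl]oxy}silane (bis-ozonide, mixture at the trioxolane carbons) | O1COOC1[C@@](C)(O[Si](CC)(CC)CC)CCC1OC(C)(C)OO1 | intermediate
7 | (2S)-2-methyl-2-[(triethylsilyl)oxy]pentanedial | O=C[C@@](C)(O[Si](CC)(CC)CC)CCC=O | intermediate
8 | ethyl (2E,6S)-2,6-dimethyl-7-oxo-6-[(triethylsilyl)oxy]hept-2-enoate | O=C[C@@](C)(O[Si](CC)(CC)CC)CC/C=C(\C)C(=O)OCC | intermediate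
9 | ethyl (2E,6S,7E)-8-methoxy-2,6-dimethyl-6-[(triethylsilyl)oxy]octa-2,7-dienoate | CO/C=C/[C@@](C)(O[Si](CC)(CC)CC)CC/C=C(\C)C(=O)OCC | intermediate
10 | (2E,6S,7E)-8-methoxy-2,6-dimethyl-6-[(triethylsilyl)oxy]octa-2,7-dien-1-ol | CO/C=C/[C@@](C)(O[Si](CC)(CC)CC)CC/C=C(\C)CO | intermediate
11 | (2E,6S,7E)-8-methoxy-2,6-dimethyl-6-[(triethylsilyl)oxy]octa-2,7-dien-1-yl acetate | CO/C=C/[C@@](C)(O[Si](CC)(CC)CC)CC/C=C(\C)COC(C)=O | intermediate
12 | triethyl{[(1E,3S,6E)-1-methoxy-3,7-dimethyl-8-(trimethylsilyl)octa-1,6-dien-3-yl]oxy}silane | CO/C=C/[C@@](C)(O[Si](CC)(CC)CC)CC/C=C(\C)C[Si](C)(C)C | intermediate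
13 | triethyl{[(1S,2R,3S)-2-(dimethoxymethyl)-1-methyl-3-(prop-1-en-2-yl)cyclopentyl]oxy}silane | C=C(C)[C@H]1CC[C@](C)(O[Si](CC)(CC)CC)[C@@H]1C(OC)OC | intermediate
14 | (1R,2S,5S)-2-methyl-5-(prop-1-en-2-yl)-2-[(triethylsilyl)oxy]cyclopentane-1-carbaldehyde | C=C(C)[C@H]1CC[C@](C)(O[Si](CC)(CC)CC)[C@@H]1C=O | intermediate
15 | ethyl (2E)-4-(diethoxyphosphoryl)-3-methylbut-2-enoate | CCOC(=O)/C=C(\C)CP(=O)(OCC)OCC | starting material
16 | lithium 1-(diethoxyphosphoryl)-4-ethoxy-2-methyl-4-oxobut-2-en-1-ide | [Li+].CCOC(=O)C=C(C)[CH-]P(=O)(OCC)OCC | intermediate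
17 | ethyl (2E,4E)-3-methyl-5-{(1R,2S,5S)-2-methyl-5-(prop-1-en-2-yl)-2-[(triethylsilyl)oxy]cyclopentyl}penta-2,4-dienoate | C=C(C)[C@H]1CC[C@](C)(O[Si](CC)(CC)CC)[C@@H]1/C=C/C(C)=C/C(=O)OCC | intermediate
18 | (2E,4E)-3-methyl-5-{(1R,2S,5S)-2-methyl-5-(prop-1-en-2-yl)-2-[(triethylsilyl)oxy]cyclopentyl}penta-2,4-dien-1-ol | C=C(C)[C@H]1CC[C@](C)(O[Si](CC)(CC)CC)[C@@H]1/C=C/C(C)=C/CO | intermediate
19 | {(2E,4E)-3-methyl-5-{(1R,2S,5S)-2-methyl-5-(prop-1-en-2-yl)-2-[(triethylsilyl)oxy]cyclopentyl}penta-2,4-dien-1-yl}triphenylphosphonium bromide | C=C(C)[C@H]1CC[C@](C)(O[Si](CC)(CC)CC)[C@@H]1/C=C/C(C)=C/C[P+](c1ccccc1)(c1ccccc1)c1ccccc1.[Br-] | intermediate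
20 | {(2E,4E)-5-[(1R,2S,5S)-2-hydroxy-2-methyl-5-(prop-1-en-2-yl)cyclopentyl]-3-methylpenta-2,4-dien-1-yl}triphenylphosphonium bromide | C=C(C)[C@H]1CC[C@](C)(O)[C@@H]1/C=C/C(C)=C/C[P+](c1ccccc1)(c1ccccc1)c1ccccc1.[Br-] | intermediate
21 | pseudoionone, (3E,5E)-6,10-dimethylundeca-3,5,9-trien-2-one | CC(C)=CCC/C(C)=C/C=C/C(C)=O | starting material
22 | (4E,6E)-3,7,11-trimethyldodeca-1,4,6,10-tetraen-3-ol (racemic) | CC(C)=CCC/C(C)=C/C=C/C(C)(O)C=C | intermediate
23 | [(2E,4E,6E)-3,7,11-trimethyldodeca-2,4,6,10-tetraen-1-yl]triphenylphosphonium bromide | CC(C)=CCC/C(C)=C/C=C/C(C)=C/C[P+](c1ccccc1)(c1ccccc1)c1ccccc1.[Br-] | intermediate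
24 | (2E,4E,6E)-2,7-dimethylocta-2,4,6-trienedial | O=C/C(C)=C/C=C/C=C(\C)C=O | starting material
25 | triphenyl[(2E,4E,6E)-3,7,11-trimethyldodeca-2,4,6,10-tetraen-1-ylidene]-λ5-phosphane | CC(C)=CCC/C(C)=C/C=C/C(C)=C/C=P(c1ccccc1)(c1ccccc1)c1ccccc1 | intermediate
26 | (2E,4E,6E,8E,10E,12E,14E)-2,7,11,15,19-pentamethylicosa-2,4,6,8,10,12,14,18-octaenal | O=C/C(C)=C/C=C/C=C(C)/C=C/C=C(C)/C=C/C=C(\C)CCC=C(C)C | intermediate
27 | (1S,2R,3S)-1-methyl-2-[(1E,3E)-3-methyl-5-(triphenyl-λ5-phosphanylidene)penta-1,3-dien-1-yl]-3-(prop-1-en-2-yl)cyclopentan-1-ol | C=C(C)[C@H]1CC[C@](C)(O)[C@@H]1/C=C/C(C)=C/C=P(c1ccccc1)(c1ccccc1)c1ccccc1 | intermediate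
28 | (1S,2R,3S)-2-[(1E,3E,5E,7E,9E,11E,13E,15E,17E,19E)-3,7,12,16,20,24-hexamethylpentacosa-1,3,5,7,9,11,13,15,17,19,23-undecaen-1-yl]-1-methyl-3-(prop-1-en-2-yl)cyclopentan-1-ol | C=C(C)[C@H]1CC[C@](C)(O)[C@@H]1/C=C/C(C)=C/C=C/C(C)=C/C=C/C=C(C)/C=C/C=C(C)/C=C/C=C(\C)CCC=C(C)C | target

## Step count and least certain steps

Total step count: 19. Longest linear sequence: 16 (steps 1–15 and 19).

**Step 11 (key step).** Facial discrimination by C5 may be weak, because with an E enol ether the methyl and silyloxy groups that flank the reacting π bond differ little in effective size. The cis-1,2 mode may also intrude, and methanol may capture the radical cation before the ring closes. A wrong C6 alone can be corrected at 14; a wrong C2/C5 relation cannot. Fallback: set out from 11. Hydrolyse the enol ether (aqueous oxalic acid, THF, 0 °C) to (2E,6S)-2,6-dimethyl-8-oxo-6-[(triethylsilyl)oxy]oct-2-en-1-yl acetate F1. Then close the same C2–C6 bond by an intramolecular Tsuji–Trost alkylation of the aldehyde through its enamine (pyrrolidine cat., Pd(PPh3)4 cat., Et3N, DMSO, rt), 5-exo at the π-allyl terminus C2. This gives the ring aldehyde directly and returns to the route at 14, with C6 free to equilibrate under the amine.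

**Step 6.** Site selection between the two formyl groups may be incomplete (double olefination, or attack at the hindered aldehyde), and the 1,5-dialdehyde may hydrate or oligomerise on handling. Fallback: set out from 5 and cleave one alkene at a time. Ozonolysis with one equivalent of ozone attacks the trisubstituted alkene first and gives, through triethyl{[(3S)-5-(5,5-dimethyl-1,2,4-trioxolan-3-yl)-3-methylpent-1-en-3-yl]oxy}silane F2 (not isolated) and PPh3, (4S)-4-methyl-4-[(triethylsilyl)oxy]hex-5-enal F3. The same stabilised ylide gives ethyl (2E,6S)-2,6-dimethyl-6-[(triethylsilyl)oxy]octa-2,7-dienoate F4. Lemieux–Johnson cleavage of the vinyl group (OsO4 cat., NaIO4, 2,6-lutidine, dioxane/H2O), which spares the electron-poor enoate, returns to the route at 8.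

**Step 10.** β-Hydride loss from the π-allyl palladium intermediate (diene formation), erosion of alkene geometry, or slow transmetalation at a temperature the enol ether tolerates may lower the yield. Fallback: set out from 10 and form the C–Si bond by displacement. MsCl, LiCl and 2,4,6-collidine in DMF give triethyl{[(1E,3S,6E)-8-chloro-1-methoxy-3,7-dimethylocta-1,6-dien-3-yl]oxy}silane F5. HSiCl3, i-Pr2NEt and CuCl (cat.) in Et2O give trichloro{(2E,6S,7E)-8-methoxy-2,6-dimethyl-6-[(triethylsilyl)oxy]octa-2,7-dien-1-yl}silane F6 (not isolated). Exhaustive methylation with MeMgBr returns to the route at 12.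

**Step 15.** Under the acid, the freed hydroxyl may capture the dienyl cation, the C5 centre may ionise, or loss of the silyl group may stay incomplete and give mixed salts. Fallback: reverse the polarity of the last coupling, setting out from 18 and 26. MnO2 oxidises 18 to (2E,4E)-3-methyl-5-{(1R,2S,5S)-2-methyl-5-(prop-1-en-2-yl)-2-[(triethylsilyl)oxy]cyclopentyl}penta-2,4-dienal F7. NaBH4 reduces 26 to (2E,4E,6E,8E,10E,12E,14E)-2,7,11,15,19-pentamethylicosa-2,4,6,8,10,12,14,18-octaen-1-ol F8, and PPh3·HBr gives [(2E,4E,6E,8E,10E,12E,14E)-2,7,11,15,19-pentamethylicosa-2,4,6,8,10,12,14,18-octaen-1-yl]triphenylphosphonium bromide F9. NaOMe forms its ylide, triphenyl[(2E,4E,6E,8E,10E,12E,14E)-2,7,11,15,19-pentamethylicosa-2,4,6,8,10,12,14,18-octaen-1-ylidene]-λ5-phosphane F10 (not isolated), which couples with F7 to give triethyl{[(1S,2R,3S)-2-[(1E,3E,5E,7E,9E,11E,13E,15E,17E,19E)-3,7,12,16,20,24-hexamethylpentacosa-1,3,5,7,9,11,13,15,17,19,23-undecaen-1-yl]-1-methyl-3-(prop-1-en-2-yl)cyclopentyl]oxy}silane F11. Bu4NF in THF at 0 °C removes the silyl group and returns to the route at 28.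

**Step 19.** Two large, poorly soluble polyene partners may react slowly and give Z-rich mixtures, while base degrades the aldehyde. Fallback: change the order of assembly, setting out from 20. Wittig reaction of 20 with the small, soluble dialdehyde 24 (excess, NaOMe) gives (2E,4E,6E,8E,10E,12E)-13-[(1R,2S,5S)-2-hydroxy-2-methyl-5-(prop-1-en-2-yl)cyclopentyl]-2,7,11-trimethyltrideca-2,4,6,8,10,12-hexaenal F12. A second Wittig reaction with 23 forms C11'=C12' last and returns to the route at 28.

## Further compounds

F1 | step 11 | (2E,6S)-2,6-dimethyl-8-oxo-6-[(triethylsilyl)oxy]oct-2-en-1-yl acetate | O=CC[C@@](C)(O[Si](CC)(CC)CC)CC/C=C(\C)COC(C)=O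
F2 | step 6 | triethyl{[(3S)-5-(5,5-dimethyl-1,2,4-trioxolan-3-yl)-3-methylpent-1-en-3-yl]oxy}silane | C=C[C@@](C)(O[Si](CC)(CC)CC)CCC1OC(C)(C)OO1
F3 | step 6 | (4S)-4-methyl-4-[(triethylsilyl)oxy]hex-5-enal | C=C[C@@](C)(O[Si](CC)(CC)CC)CCC=O
F4 | step 6 | ethyl (2E,6S)-2,6-dimethyl-6-[(triethylsilyl)oxy]octa-2,7-dienoate | C=C[C@@](C)(O[Si](CC)(CC)CC)CC/C=C(\C)C(=O)OCC
F5 | step 10 | triethyl{[(1E,3S,6E)-8-chloro-1-methoxy-3,7-dimethylocta-1,6-dien-3-yl]oxy}silane | CO/C=C/[C@@](C)(O[Si](CC)(CC)CC)CC/C=C(\C)CCl
F6 | step 10 | trichloro{(2E,6S,7E)-8-methoxy-2,6-dimethyl-6-[(triethylsilyl)oxy]octa-2,7-dien-1-yl}silane | CO/C=C/[C@@](C)(O[Si](CC)(CC)CC)CC/C=C(\C)C[Si](Cl)(Cl)Cl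
F7 | step 15 | (2E,4E)-3-methyl-5-{(1R,2S,5S)-2-methyl-5-(prop-1-en-2-yl)-2-[(triethylsilyl)oxy]cyclopentyl}penta-2,4-dienal | C=C(C)[C@H]1CC[C@](C)(O[Si](CC)(CC)CC)[C@@H]1/C=C/C(C)=C/C=O
F8 | step 15 | (2E,4E,6E,8E,10E,12E,14E)-2,7,11,15,19-pentamethylicosa-2,4,6,8,10,12,14,18-octaen-1-ol | OC/C(C)=C/C=C/C=C(C)/C=C/C=C(C)/C=C/C=C(\C)CCC=C(C)C
F9 | step 15 | [(2E,4E,6E,8E,10E,12E,14E)-2,7,11,15,19-pentamethylicosa-2,4,6,8,10,12,14,18-octaen-1-yl]triphenylphosphonium bromide | [Br-].c1ccc(cc1)[P+](c1ccccc1)(c1ccccc1)C/C(C)=C/C=C/C=C(C)/C=C/C=C(C)/C=C/C=C(\C)CCC=C(C)C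
F10 | step 15 | triphenyl[(2E,4E,6E,8E,10E,12E,14E)-2,7,11,15,19-pentamethylicosa-2,4,6,8,10,12,14,18-octaen-1-ylidene]-λ5-phosphane | c1ccc(cc1)P(c1ccccc1)(c1ccccc1)=C/C(C)=C/C=C/C=C(C)/C=C/C=C(C)/C=C/C=C(\C)CCC=C(C)C
F11 | step 15 | triethyl{[(1S,2R,3S)-2-[(1E,3E,5E,7E,9E,11E,13E,15E,17E,19E)-3,7,12,16,20,24-hexamethylpentacosa-1,3,5,7,9,11,13,15,17,19,23-undecaen-1-yl]-1-methyl-3-(prop-1-en-2-yl)cyclopentyl]oxy}silane | C=C(C)[C@H]1CC[C@](C)(O[Si](CC)(CC)CC)[C@@H]1/C=C/C(C)=C/C=C/C(C)=C/C=C/C=C(C)/C=C/C=C(C)/C=C/C=C(\C)CCC=C(C)C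
F12 | step 19 | (2E,4E,6E,8E,10E,12E)-13-[(1R,2S,5S)-2-hydroxy-2-methyl-5-(prop-1-en-2-yl)cyclopentyl]-2,7,11-trimethyltrideca-2,4,6,8,10,12-hexaenal | C=C(C)[C@H]1CC[C@](C)(O)[C@@H]1/C=C/C(C)=C/C=C/C(C)=C/C=C/C=C(\C)C=O
A1 | alternative 1 | (S)-limonene, (4S)-1-methyl-4-(prop-1-en-2-yl)cyclohex-1-ene | CC1=CC[C@H](CC1)C(C)=C
A2 | alternative 1 | (3S)-6-oxo-3-(prop-1-en-2-yl)heptanoic acid | OC(=O)C[C@H](CCC(C)=O)C(C)=C
A3 | alternative 1 | (1R,2S,5S)-5-methyl-2-(prop-1-en-2-yl)-6-oxabicyclo[3.2.0]heptan-7-one | C=C(C)[C@H]1CC[C@]2(C)OC(=O)[C@H]12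
A4 | alternative 2 | cyclopent-2-en-1-one | O=C1C=CCC1
A5 | alternative 2 | (2S,3S)-2-(dimethoxymethyl)-3-(prop-1-en-2-yl)cyclopentan-1-one | C=C(C)[C@H]1CCC(=O)[C@@H]1C(OC)OC
A6 | alternative 3 | (1R,2S,5S,6R)-2-hydroxy-6-{[(4-methoxybenzyl)oxy]methyl}-2,5-dimethyl-5-[(triethylsilyl)oxy]cyclohexyl methanesulfonate | C[C@]1(O)CC[C@](C)(O[Si](CC)(CC)CC)[C@H](COCc2ccc(OC)cc2)[C@H]1OS(C)(=O)=O
A7 | alternative 3 | 1-[(1S,2S,3S)-2-{[(4-methoxybenzyl)oxy]methyl}-3-methyl-3-[(triethylsilyl)oxy]cyclopentyl]ethan-1-one | CC(=O)[C@H]1CC[C@](C)(O[Si](CC)(CC)CC)[C@@H]1COCc1ccc(OC)cc1
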